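Percent of the starting material charged is the unit to reckon in, and the number to watch in it is the pair, target plus isomer of the product.

| setting | theta | epsilon | flask |
|---|---|---|---|
| starting material | 0.020 M | 0.020 M | 0.020 M |
| coupling partner | 0.030 M | 0.030 M | 0.0300 M |
| second substrate | 0.040 M | 0.040 M | 0.0400 M |
| temperature | 0 °C | 6 °C | 0 °C |
| remark | the very flask that is asked about, followed so far | run made earlier |  |
| time |  |  | 2.5 h |

- theta (time / min: target / %, starting material / %): 10.0: 63.0, 30.8; 30.0: 58.8, 24.7; 50.0: 51.7, 24.0; 80.0: 42.3, 24.2; 120: 34.5, 23.4; 150: 32.4, 23.4
- epsilon (time / min: target / %, starting material / %): 10.0: 63.9, 24.4; 30.0: 49.7, 21.3; 50.0: 40.4, 21.0; 80.0: 35.3, 20.7; 120: 33.4, 20.9; 150: 33.2, 21.2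

(readings scatter by 0.5 percentage points)

- west: change nothing and wait 2.5 h more
- north-west: at 2.5 h add coupling partner, 100% of the amount charged, then wait 2.5 h
- south: at 2.5 h take out 90% of the target then present, then wait 2.5 h
- south-west: at 2.5 h raise the temperature by 25 K, then wait 2.5 h

- removed target is counted in
- steps that have been proposed: target <-> isomer of the product; second substrate <-> dormant form; starting material + coupling partner -> target; 2 second substrate -> self-condensation product; second substrate + coupling partner -> second product
- additions bring no volume worth counting

- target, in percent of the starting material first charged, at 2.5 h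
- the remedy with the largest gain of target, or "none" below 2 percentage points (west / north-west / south / south-west / none)
- target present, with what was taken out counted in, in percent of the starting material first charged, after west
- target present, with what was taken out counted in, in percent of the starting material first charged, after south

In theta the starting material stands at 24.0% by 50.0 min and at 23.4% at the end, while the target falls from 51.7% to 32.4%. So coupling has stopped, and the pair, 76.6%, is being shared out anew: kinetic control has handed over to thermodynamic control. "Now" is therefore close to the last reading, 32.4%, and the question is where the target's fraction of the pair comes to rest.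

A first guess is the levelled epsilon run, 42.1%. But theta already stands at 42.3% and is still falling, so at 0 °C the rest lies lower. The fractions at the equally spaced 10.0 min, 80.0 min and 150 min are 91.0%, 55.8% and 42.3%. Their shrinking steps give a half-life of 50.6 min and a rest at 33.9%: this is the resting share, the target's fraction of the pair once exchange has stopped. The objection is that coupling was still running at 10.0 min. Yet the curve, run back to 50.0 min, gives 51.3% against the reading 51.7%, so we keep it.

A further wait leaves 12.8% of any distance from rest. So we reckon 26.8% after west, 43.6% after south, and 36.7% after north-west if the whole of the starting material couples. Warming moves the rest itself. Stretching the two isomer-to-target ratios, 1.95 and 1.37, straight over 25 K gives a share of 68.8%, so 52.7% of target, the largest of the four. That stretch is long, but south-west stays ahead while the warm share exceeds 56.9%.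

The forecast gives 32.3% now, 31.4% after west, 48% after south and south as best, and says that south-west “adds little, because partner is still missing”. We differ from it on west, on south and on the best remedy.

The flask gives 31.8%, then 27.0% after west and 43.8% after south, and the best is south-west, at 17 percentage points against 12 points for south.

    target ⇌ isomer of the product (K = 1.90, k = 0.0100 min⁻¹, Ea = 84.0 kJ mol⁻¹, ΔH = −32.0 kJ mol⁻¹)
    second substrate ⇌ dormant form (K = 0.540, k = 0.0560 min⁻¹, Ea = 79.0 kJ mol⁻¹, ΔH = −49.0 kJ mol⁻¹)
    starting material + coupling partner → target (k = 13.0 M⁻¹ min⁻¹, Ea = 56.0 kJ mol⁻¹)
    2 second substrate → self-condensation product (k = 1.70 M⁻¹ min⁻¹, Ea = 39.0 kJ mol⁻¹)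
    second substrate + coupling partner → second product (k = 6.80 M⁻¹ min⁻¹, Ea = 39.0 kJ mol⁻¹)
    (constants at 0 °C)

In this flask the half-life of starting material by coupling alone, with the other concentrations as charged, is 1.8 min, far shorter than the 45.4 min relaxation half-life of target and isomer of the product, and the flask holds 64.5% target and 7.98% isomer at 15.0 min. Left to 1500 min it holds 26.4% target, where pair times resting share gives 26.0%, and for the neighbour flask stopped at 1.5 h the same curve gives 40.6%, and that flask holds 40.0%.

(The data are simulated with constants of no real substance; noise was put on by code.)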